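**Retrosynthetic overview**
1. Target 15 ⇐ 14 by allylic C–H oxidation at C7; 14 ⇐ 13 by Baeyer–Villiger oxidation (6-acetyl → 6-acetoxy, retention).
2. 13 ⇐ acyclic trienone 12 by one catalytic enantioselective intramolecular Diels–Alder reaction (bonds C5–C10 and C6–C7), which closes rings A and B together and sets C5, C6 and C10.
3. 12 ⇐ dienyl triflate 6 + 2,2-dimethylpent-4-enal 7 (C1–C5, B-alkyl Suzuki) + acetonylidene ylide 10 (C6 and the acetyl group).
4. 6 ⇐ 3-substituted pentane-2,4-dione 4 (Z-enol triflate, methylenation) ⇐ (R)-3-methylcyclohexanone 1 (acetylation, retro-Claisen opening, acetylation), which supplies C13.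
5. Ring order: no ring of the target exists before step 8, where both carbocycles form at once; the ring of 1/2 is only a carrier and is opened in step 2.

Assumption: the SMILES is taken literally, i.e. labdane numbering 5R,6S,10S,13R, a cis-fused decalin with H-5, CH3-10 and 6-OAc on one face; the oxazaborolidinium catalyst in step 8 is used as the enantiomer that delivers the drawn ring configuration.

Labdane numbering (C1–C20) is used in the explanations.

**Step 1**
Reactants: 1 (R)-3-methylcyclohexanone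
Product: 2 (5R)-2-acetyl-5-methylcyclohexan-1-one (keto/enol mixture, C2 undefined)
Conditions: NaH, EtOAc, THF, 0 → 40 °C; aq. HCl
Reagents that add atoms: ethyl acetate, CCOC(C)=O
Why: Claisen-type C-acylation of the ketone enolate is reversible and settles on the α-carbon remote from the methyl group (as in formylation of 3-methylcyclohexanone), and the stereocentre, β to the carbonyl, is not touched.

**Step 2**
Reactants: 2 (5R)-2-acetyl-5-methylcyclohexan-1-one
Product: 3 methyl (3R)-3-methyl-7-oxooctanoate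
Conditions: In(OTf)3 (5 mol %), MeOH, 80 °C
Reagents that add atoms: methanol, CO
Why: Lewis-acid-catalysed retro-Claisen alcoholysis, in which methanol adds to the ring carbonyl of the 2-acylcyclohexanone and C1–C2 cleavage opens the ring to the keto ester, so the ring stereocentre becomes C13 (R) with nothing epimerisable next to it.

**Step 3**
Reactants: 3 methyl (3R)-3-methyl-7-oxooctanoate
Product: 4 methyl (3R)-6-acetyl-3-methyl-7-oxooctanoate
Conditions: Ac2O, BF3·2AcOH, TsOH (cat.), rt; then NaOAc, H2O, reflux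
Reagents that add atoms: acetic anhydride, CC(=O)OC(C)=O
Why: BF3-mediated acylation of a methyl alkyl ketone goes through the more substituted enol, so the acetyl enters at the methylene (future C9) and gives the symmetric 3-substituted pentane-2,4-dione after cleavage of the BF2 chelate, while the ester is inert.

**Step 4**
Reactants: 4 methyl (3R)-6-acetyl-3-methyl-7-oxooctanoate
Product: 5 methyl (3R,6Z)-6-acetyl-3-methyl-7-{[(trifluoromethyl)sulfonyl]oxy}oct-6-enoate
Conditions: Tf2O, aq. LiOH, toluene, 0–5 °C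
Reagents that add atoms: trifluoromethanesulfonic anhydride, O=S(=O)(OS(=O)(=O)C(F)(F)F)C(F)(F)F
Why: O-triflation of the lithium-chelated U-shaped enolate gives the enol triflate with OTf cis to the remaining acetyl (Z); the two carbonyls are equivalent, so only geometry matters, and this geometry later puts the tether on the inside of the diene.

**Step 5**
Reactants: 5 methyl (3R,6Z)-6-acetyl-3-methyl-7-{[(trifluoromethyl)sulfonyl]oxy}oct-6-enoate
Product: 6 methyl (3R,6Z)-3-methyl-6-(prop-1-en-2-yl)-7-{[(trifluoromethyl)sulfonyl]oxy}oct-6-enoate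
Conditions: Zn, CH2Br2, TiCl4, THF/CH2Cl2, 0 °C → rt
Reagents that add atoms: dibromomethane, BrCBr
Why: Takai–Lombardo methylenation with a non-basic gem-dimetallic reagent converts the hindered, enolisable ketone into the isopropenyl group (C7, C8, C17) without attacking the methyl ester or the enol triflate and without E/Z leakage.

**Step 6**
Reactants: 6 methyl (3R,6Z)-3-methyl-6-(prop-1-en-2-yl)-7-{[(trifluoromethyl)sulfonyl]oxy}oct-6-enoate; 7 2,2-dimethylpent-4-enal
Product: 9 methyl (3R,6Z)-12-hydroxy-3,7,11,11-tetramethyl-6-(prop-1-en-2-yl)dodec-6-enoate, via 9-[4,4-dimethyl-5-(9-borabicyclo[3.3.1]nonan-9-yloxy)pentyl]-9-borabicyclo[3.3.1]nonane 8 (not isolated)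
Conditions: 7, 9-BBN (2.2 equiv), THF, 0 °C → rt; then 6, Pd(dppf)Cl2 (5 mol %), AsPh3, 3 M aq. K3PO4, DMF, rt → 45 °C
Reagents that add atoms: none
Why: 9-BBN reduces the aldehyde and hydroborates the terminal alkene anti-Markovnikov, and B-alkyl Suzuki–Miyaura coupling of the primary alkylborane with the dienyl triflate proceeds with retention of alkene geometry, so the C1–C5 chain ends up cis to the isopropenyl group.

**Step 7**
Reactants: 9 methyl (3R,6Z)-12-hydroxy-3,7,11,11-tetramethyl-6-(prop-1-en-2-yl)dodec-6-enoate; 10 1-(triphenyl-λ5-phosphanylidene)propan-2-one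
Product: 12 methyl (3R,6Z,12E)-3,7,11,11-tetramethyl-14-oxo-6-(prop-1-en-2-yl)pentadeca-6,12-dienoate, via methyl (3R,6Z)-3,7,11,11-tetramethyl-12-oxo-6-(prop-1-en-2-yl)dodec-6-enoate 11 (not isolated)
Conditions: TPAP (5 mol %), NMO, 4 Å MS, CH2Cl2, rt; then 10 (3 equiv), 40 °C
Reagents that add atoms: none
Why: Ley–Griffith oxidation to the non-enolisable neopentyl aldehyde followed in the same flask by Wittig olefination with the stabilised ylide gives the (E)-enone, at a temperature well below that of the uncatalysed cycloaddition.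

**Step 8**
Reactants: 12 methyl (3R,6Z,12E)-3,7,11,11-tetramethyl-14-oxo-6-(prop-1-en-2-yl)pentadeca-6,12-dienoate
Product: 13 methyl (3R)-5-[(4R,4aR,8aS)-4-acetyl-2,5,5,8a-tetramethyl-3,4,4a,5,6,7,8,8a-octahydronaphthalen-1-yl]-3-methylpentanoate
Conditions: B-o-tolyl oxazaborolidine from diphenylprolinol, activated with Tf2NH (20 mol %; catalyst enantiomer chosen for the 4R,4aR,8aS adduct), CH2Cl2, −40 → −20 °C
Reagents that add atoms: none
Why: Proposed new method: an enantioselective intramolecular Diels–Alder reaction under chiral cationic oxazaborolidine catalysis, extended to a terminally activated trienone whose tetrasubstituted diene creates the C10 quaternary centre; the boron-bound s-trans enone is shielded on one face so the diene adds to the C5-Re/C6-Re face (absolute configuration), the tether sits on the inside (Z) position of the diene and can reach C5 only through the exo-tether/endo-acetyl transition state, which enforces cis ring fusion (CH3-10 and H-5 cis) and places the acetyl cis to both; the closest known chemistry is oxazaborolidinium-catalysed inter- and intramolecular Diels–Alder reactions of enones and enals and Lewis-acid-promoted cycloadditions of (Z)-diene decatrienes, which give only cis-fused products.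

**Step 9**
Reactants: 13 methyl (3R)-5-[(4R,4aR,8aS)-4-acetyl-2,5,5,8a-tetramethyl-3,4,4a,5,6,7,8,8a-octahydronaphthalen-1-yl]-3-methylpentanoate
Product: 14 methyl (3R)-5-[(4R,4aR,8aS)-4-acetoxy-2,5,5,8a-tetramethyl-3,4,4a,5,6,7,8,8a-octahydronaphthalen-1-yl]-3-methylpentanoate
Conditions: Me3SiOOSiMe3 (2 equiv), TMSOTf (20 mol %), CH2Cl2, −40 → −20 °C
Reagents that add atoms: bis(trimethylsilyl) peroxide, C[Si](C)(C)OO[Si](C)(C)C
Why: Baeyer–Villiger oxidation with the non-epoxidising silyl peroxide/TMSOTf system, in which the secondary ring carbon migrates in preference to methyl with retention, so the C6 configuration set in step 8 becomes the 6-acetate while the tetrasubstituted alkene survives.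

**Step 10**
Reactants: 14 methyl (3R)-5-[(4R,4aR,8aS)-4-acetoxy-2,5,5,8a-tetramethyl-3,4,4a,5,6,7,8,8a-octahydronaphthalen-1-yl]-3-methylpentanoate
Product: 15 methyl (3R)-5-[(4S,4aR,8aS)-4-acetoxy-2,5,5,8a-tetramethyl-3-oxo-3,4,4a,5,6,7,8,8a-octahydronaphthalen-1-yl]-3-methylpentanoate (CNP0192224.1)
Conditions: Rh2(cap)4 (1 mol %), t-BuOOH (70 % aq., 5 equiv), DCE, 40 °C
Reagents that add atoms: tert-butyl hydroperoxide, CC(C)(C)OO
Why: Rh2(cap)4/t-BuOOH allylic oxidation (peroxyl-radical H-abstraction, then collapse of the allylic peroxide) of the ring allylic CH2, as in the oxidation of Δ8-labdenes and drimenes to 7-oxo-8-enes, gives the enone; no stereocentre is formed, and C6 should already hold the more stable configuration with OAc trans to the C4 branch.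

**Compound list**
1 | (R)-3-methylcyclohexanone | C[C@@H]1CCCC(=O)C1 | starting material
2 | (5R)-2-acetyl-5-methylcyclohexan-1-one | C[C@@H]1CCC(C(C)=O)C(=O)C1 | intermediate
3 | methyl (3R)-3-methyl-7-oxooctanoate | COC(=O)C[C@H](C)CCCC(C)=O | intermediate
4 | methyl (3R)-6-acetyl-3-methyl-7-oxooctanoate | COC(=O)C[C@H](C)CCC(C(C)=O)C(C)=O | intermediate
5 | methyl (3R,6Z)-6-acetyl-3-methyl-7-{[(trifluoromethyl)sulfonyl]oxy}oct-6-enoate | COC(=O)C[C@H](C)CC/C(C(C)=O)=C(\C)OS(=O)(=O)C(F)(F)F | intermediate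
6 | methyl (3R,6Z)-3-methyl-6-(prop-1-en-2-yl)-7-{[(trifluoromethyl)sulfonyl]oxy}oct-6-enoate | COC(=O)C[C@H](C)CC/C(C(C)=C)=C(\C)OS(=O)(=O)C(F)(F)F | intermediate
7 | 2,2-dimethylpent-4-enal | C=CCC(C)(C)C=O | starting material
8 | 9-[4,4-dimethyl-5-(9-borabicyclo[3.3.1]nonan-9-yloxy)pentyl]-9-borabicyclo[3.3.1]nonane | C1CCC2CCCC1B2CCCC(C)(C)COB1C2CCCC1CCC2 | intermediate
9 | methyl (3R,6Z)-12-hydroxy-3,7,11,11-tetramethyl-6-(prop-1-en-2-yl)dodec-6-enoate | COC(=O)C[C@H](C)CC/C(C(C)=C)=C(\C)CCCC(C)(C)CO | intermediate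
10 | 1-(triphenyl-λ5-phosphanylidene)propan-2-one | CC(=O)C=P(c1ccccc1)(c1ccccc1)c1ccccc1 | starting material
11 | methyl (3R,6Z)-3,7,11,11-tetramethyl-12-oxo-6-(prop-1-en-2-yl)dodec-6-enoate | COC(=O)C[C@H](C)CC/C(C(C)=C)=C(\C)CCCC(C)(C)C=O | intermediate
12 | methyl (3R,6Z,12E)-3,7,11,11-tetramethyl-14-oxo-6-(prop-1-en-2-yl)pentadeca-6,12-dienoate | COC(=O)C[C@H](C)CC/C(C(C)=C)=C(\C)CCCC(C)(C)/C=C/C(C)=O | intermediate
13 | methyl (3R)-5-[(4R,4aR,8aS)-4-acetyl-2,5,5,8a-tetramethyl-3,4,4a,5,6,7,8,8a-octahydronaphthalen-1-yl]-3-methylpentanoate | COC(=O)C[C@H](C)CCC1=C(C)C[C@@H](C(C)=O)[C@@H]2C(C)(C)CCC[C@]12C | intermediate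
14 | methyl (3R)-5-[(4R,4aR,8aS)-4-acetoxy-2,5,5,8a-tetramethyl-3,4,4a,5,6,7,8,8a-octahydronaphthalen-1-yl]-3-methylpentanoate | COC(=O)C[C@H](C)CCC1=C(C)C[C@@H](OC(C)=O)[C@@H]2C(C)(C)CCC[C@]12C | intermediate
15 | methyl (3R)-5-[(4S,4aR,8aS)-4-acetoxy-2,5,5,8a-tetramethyl-3-oxo-3,4,4a,5,6,7,8,8a-octahydronaphthalen-1-yl]-3-methylpentanoate | COC(=O)C[C@H](C)CCC1=C(C)C(=O)[C@@H](OC(C)=O)[C@@H]2C(C)(C)CCC[C@]12C | target

**Total step count:** 10. **Longest linear sequence:** 10 steps (1 → 15).

**Three steps most likely to fail**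

Step 8. The C5–C10 bond joins a fully substituted diene terminus to a neopentyl β-carbon, the tether-enforced regiochemistry is electronically mismatched for this diene, and the strongly acidic catalyst may protonate the diene and scramble the C9=C10 geometry (leaking trans-fused product); the enantioselectivity is unknown. The fallback sets out from 12 and comes back at 13, and replaces Lewis-acid activation of the ketone by a cationic (Gassman-type) cycloaddition with a chiral acetal as controller. Trienone 12 is ketalised with (2R,3R)-2,3-bis(trimethylsilyloxy)butane and catalytic TMSOTf at −78 °C to methyl (3R,6Z,12E)-3,7,11,11-tetramethyl-6-(prop-1-en-2-yl)-13-[(4R,5R)-2,4,5-trimethyl-1,3-dioxolan-2-yl]trideca-6,12-dienoate F1. Further TMSOTf at −78 → −40 °C opens the dioxolane to the alkoxy-allyl cation, a far stronger dienophile, which closes both rings to methyl (3R)-5-{(4R,4aR,8aS)-2,5,5,8a-tetramethyl-4-[(4R,5R)-2,4,5-trimethyl-1,3-dioxolan-2-yl]-3,4,4a,5,6,7,8,8a-octahydronaphthalen-1-yl}-3-methylpentanoate F2. The facial sense of this auxiliary is not established; the diastereomers are separated at this stage and the diol antipode is changed if needed. PPTS in wet acetone then releases 13.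

Step 9. The silyl peroxide system may be too sluggish for a hindered acyclic methyl ketone, and any peracid strong enough for the Baeyer–Villiger step will epoxidise the tetrasubstituted alkene first. The fallback sets out from 13 and comes back at 14, and accepts the epoxidation and then repairs it. mCPBA (3 equiv, Na2HPO4, CH2Cl2, rt → 40 °C) epoxidises C8=C9 and then converts the acetyl group with retention, giving methyl (3R)-5-[(4R,4aR,8aS)-4-acetoxy-1,2-epoxy-2,5,5,8a-tetramethyldecahydronaphthalen-1-yl]-3-methylpentanoate F3 (epoxide face immaterial). Cp2TiCl (Cp2TiCl2, Zn, THF, rt) then deoxygenates the tetrasubstituted epoxide through the β-titanoxy radical, which restores the alkene and gives 14; acetate and ester are inert to Ti(III).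

Step 10. The C7–H bonds are deactivated by the vicinal acetoxy group, so oxidation at C11 (side chain) or C17 may compete, and the α-acetoxy enone could epimerise at C6. The fallback sets out from 5 and comes back at 15, and carries the C7 oxygen through the cycloaddition on the diene instead of adding it at the end.
- Triflate 5 is coupled with borane 8 under the step 6 conditions, before methylenation, to give methyl (3R,6Z)-6-acetyl-12-hydroxy-3,7,11,11-tetramethyldodec-6-enoate F4.
- Wittig reaction with methoxymethylenetriphenylphosphorane (MeOCH2PPh3Cl, KHMDS, THF, −78 → 0 °C) gives methyl (3R,6Z)-12-hydroxy-6-[(1E)-1-methoxyprop-1-en-2-yl]-3,7,11,11-tetramethyldodec-6-enoate F5; the E enol ether is the reactive isomer.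
- TPAP/NMO gives methyl (3R,6Z)-6-[(1E)-1-methoxyprop-1-en-2-yl]-3,7,11,11-tetramethyl-12-oxododec-6-enoate F6, and ylide 10 in the same flask gives methyl (3R,6Z,12E)-6-[(1E)-1-methoxyprop-1-en-2-yl]-3,7,11,11-tetramethyl-14-oxopentadeca-6,12-dienoate F7.
- The step 8 catalyst, in the enantiomer that leads to the 4aR,8aS series and now acting on an electronically matched donor diene, gives methyl (3R)-5-[(3S,4S,4aR,8aS)-4-acetyl-3-methoxy-2,5,5,8a-tetramethyl-3,4,4a,5,6,7,8,8a-octahydronaphthalen-1-yl]-3-methylpentanoate F8.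
- The step 9 Baeyer–Villiger conditions give methyl (3R)-5-[(3R,4S,4aR,8aS)-4-acetoxy-3-methoxy-2,5,5,8a-tetramethyl-3,4,4a,5,6,7,8,8a-octahydronaphthalen-1-yl]-3-methylpentanoate F9.
- DDQ in wet CH2Cl2 oxidises the allylic methyl ether (hydride abstraction, collapse of the hemiacetal) to 15.

**Further compounds**
F1 | step 8 | methyl (3R,6Z,12E)-3,7,11,11-tetramethyl-6-(prop-1-en-2-yl)-13-[(4R,5R)-2,4,5-trimethyl-1,3-dioxolan-2-yl]trideca-6,12-dienoate | COC(=O)C[C@H](C)CC/C(C(C)=C)=C(\C)CCCC(C)(C)/C=C/C1(C)O[C@H](C)[C@@H](C)O1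
F2 | step 8 | methyl (3R)-5-{(4R,4aR,8aS)-2,5,5,8a-tetramethyl-4-[(4R,5R)-2,4,5-trimethyl-1,3-dioxolan-2-yl]-3,4,4a,5,6,7,8,8a-octahydronaphthalen-1-yl}-3-methylpentanoate | COC(=O)C[C@H](C)CCC1=C(C)C[C@@H](C3(C)O[C@H](C)[C@@H](C)O3)[C@@H]2C(C)(C)CCC[C@]12C
F3 | step 9 | methyl (3R)-5-[(4R,4aR,8aS)-4-acetoxy-1,2-epoxy-2,5,5,8a-tetramethyldecahydronaphthalen-1-yl]-3-methylpentanoate | COC(=O)C[C@H](C)CCC12OC1(C)C[C@@H](OC(C)=O)[C@@H]3C(C)(C)CCC[C@]23C
F4 | step 10 | methyl (3R,6Z)-6-acetyl-12-hydroxy-3,7,11,11-tetramethyldodec-6-enoate | COC(=O)C[C@H](C)CC/C(C(C)=O)=C(\C)CCCC(C)(C)CO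
F5 | step 10 | methyl (3R,6Z)-12-hydroxy-6-[(1E)-1-methoxyprop-1-en-2-yl]-3,7,11,11-tetramethyldodec-6-enoate | COC(=O)C[C@H](C)CC/C(/C(C)=C/OC)=C(\C)CCCC(C)(C)CO
F6 | step 10 | methyl (3R,6Z)-6-[(1E)-1-methoxyprop-1-en-2-yl]-3,7,11,11-tetramethyl-12-oxododec-6-enoate | COC(=O)C[C@H](C)CC/C(/C(C)=C/OC)=C(\C)CCCC(C)(C)C=O
F7 | step 10 | methyl (3R,6Z,12E)-6-[(1E)-1-methoxyprop-1-en-2-yl]-3,7,11,11-tetramethyl-14-oxopentadeca-6,12-dienoate | COC(=O)C[C@H](C)CC/C(/C(C)=C/OC)=C(\C)CCCC(C)(C)/C=C/C(C)=O
F8 | step 10 | methyl (3R)-5-[(3S,4S,4aR,8aS)-4-acetyl-3-methoxy-2,5,5,8a-tetramethyl-3,4,4a,5,6,7,8,8a-octahydronaphthalen-1-yl]-3-methylpentanoate | COC(=O)C[C@H](C)CCC1=C(C)[C@@H](OC)[C@@H](C(C)=O)[C@@H]2C(C)(C)CCC[C@]12C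
F9 | step 10 | methyl (3R)-5-[(3R,4S,4aR,8aS)-4-acetoxy-3-methoxy-2,5,5,8a-tetramethyl-3,4,4a,5,6,7,8,8a-octahydronaphthalen-1-yl]-3-methylpentanoate | COC(=O)C[C@H](C)CCC1=C(C)[C@@H](OC)[C@@H](OC(C)=O)[C@@H]2C(C)(C)CCC[C@]12C
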